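**Strategy**

Everything rests on the C2–C3 bond of ring A (octahydronaphthalene numbering: C1 bears the dienoic acid, C2 the butenyl group, C3 a methyl group; ring B is C4a, C5–C8, C8a). C2 is β to the side-chain carbon on C1 and sits between the C3=C4 and butenyl alkenes. The precursor is therefore a monocyclic ring-B compound: C8a carries a 2-substituted (2E,4E)-dienal made from tiglic aldehyde, C4a a (Z)-alkenylstannane. Copper-mediated 6-endo conjugate addition of the alkenyl carbon (C3) to the dienal β-carbon (C2) closes ring A, leaves the C3=C4 alkene and the intact butenyl group, and sets C2 and C1 from the C4a/C8a stereocentres, themselves set by one catalytic Diels–Alder reaction.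

Key step: step 12

Remarks on the chemistry (one line each):
- Locants C1–C8a in the Why lines are those of the target's octahydronaphthalene (C7 carries the sulfate, C8 the ring-B methyl); compound names use their own locants.
- Assumption: the (R)-prolinol-derived oxazaborolidinium salt is written in step 3; if its facial sense is the opposite one, the (S)-prolinol-derived salt is used and nothing else changes.
- Assumption: the target is taken as the free acid drawn (hydrogen sulfate and carboxylic acid), obtained by cold acidification of its salt.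

**Route**

Step 1
Reactants: 1 3-(benzyloxy)propanal; 2 1-(triphenyl-λ5-phosphanylidene)propan-2-one
Product: 3 (3E)-6-(benzyloxy)hex-3-en-2-one
Conditions: CH2Cl2, 40 °C
Reagents that add atoms: none
Why: Wittig olefination with a stabilised ylide should give the (E)-enone under neutral conditions that spare the β-alkoxy aldehyde.

Step 2
Reactants: 3 (3E)-6-(benzyloxy)hex-3-en-2-one
Product: 4 tri(propan-2-yl){[(3E)-6-(benzyloxy)hexa-1,3-dien-2-yl]oxy}silane
Conditions: LiN(i-Pr)2, THF, −78 °C; then i-Pr3SiOTf, −78 to 0 °C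
Reagents that add atoms: triisopropylsilyl trifluoromethanesulfonate, CC(C)[Si](C(C)C)(C(C)C)OS(=O)(=O)C(F)(F)F
Why: kinetic deprotonation at the methyl group and O-silylation of the cross-conjugated enolate (silyl enol ether formation) should give the 2-silyloxy-1,3-diene with the (E)-alkene untouched.

Step 3
Reactants: 4 tri(propan-2-yl){[(3E)-6-(benzyloxy)hexa-1,3-dien-2-yl]oxy}silane; 5 2,2,2-trifluoroethyl prop-2-enoate
Product: 6 2,2,2-trifluoroethyl (1S,2R)-2-[2-(benzyloxy)ethyl]-4-{[tri(propan-2-yl)silyl]oxy}cyclohex-3-ene-1-carboxylate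
Conditions: 5 (1.5 equiv), 20 mol % of the salt from (R)-3,3-diphenyl-1-(2-methylphenyl)tetrahydro-1H,3H-pyrrolo[1,2-c][1,3,2]oxazaborole and HN(SO2CF3)2, CH2Cl2, −78 to −40 °C
Reagents that add atoms: none
Why: catalytic enantioselective Diels–Alder reaction in which the silyloxy ("para") and alkyl ("ortho") directing effects both join the CH2 terminus of the diene to the acrylate β-carbon, the endo transition state places the ester cis to the side chain, and the catalyst shields one acrylate face, which sets C4a and C8a together.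

Step 4
Reactants: 6 2,2,2-trifluoroethyl (1S,2R)-2-[2-(benzyloxy)ethyl]-4-{[tri(propan-2-yl)silyl]oxy}cyclohex-3-ene-1-carboxylate
Product: 7 2,2,2-trifluoroethyl (1S,2R,3R)-2-[2-(benzyloxy)ethyl]-3-methyl-4-oxocyclohexane-1-carboxylate
Conditions: Bu4N[Ph3SiF2] (1.1 equiv), MeI (5 equiv), THF, −40 to 0 °C
Reagents that add atoms: iodomethane, CI
Why: fluoride cleaves the silyl enol ether to the regiodefined ammonium enolate, whose C-methylation (enolate alkylation) should occur on the ring face anti to the adjacent side chain and the cis ester, so that the C8 methyl ends trans to the side chain.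

Step 5
Reactants: 7 2,2,2-trifluoroethyl (1S,2R,3R)-2-[2-(benzyloxy)ethyl]-3-methyl-4-oxocyclohexane-1-carboxylate
Product: 8 2,2,2-trifluoroethyl (1S,2R,3R,4S)-2-[2-(benzyloxy)ethyl]-4-hydroxy-3-methylcyclohexane-1-carboxylate
Conditions: LiBH(s-Bu)3 (L-Selectride, 1.1 equiv), THF, −78 °C; then H2O
Reagents that add atoms: none
Why: diastereoselective ketone reduction in which the bulky hydride attacks from the equatorial direction of the chair with methyl and side chain equatorial, which should give the axial C7 alcohol cis to the methyl group while the ester survives at −78 °C.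

Step 6
Reactants: 8 2,2,2-trifluoroethyl (1S,2R,3R,4S)-2-[2-(benzyloxy)ethyl]-4-hydroxy-3-methylcyclohexane-1-carboxylate
Product: 10 (4aR,5R,6S,8aS)-6-hydroxy-5-methyl-3,4,4a,5,6,7,8,8a-octahydro-1H-isochromen-1-one, via diol ester 9 (not isolated)
Conditions: H2 (1 atm), Pd/C, EtOAc, 20 °C; then pyridinium p-toluenesulfonate (cat.), toluene, 60 °C
Reagents that add atoms: none
Why: hydrogenolysis of the benzyl ether frees the primary alcohol, which acylates on the cis-disposed activated ester (lactonisation) to give the cis-fused δ-lactone, while the C7 hydroxyl is trans to the ester across the ring and cannot lactonise.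

Step 7
Reactants: 10 (4aR,5R,6S,8aS)-6-hydroxy-5-methyl-3,4,4a,5,6,7,8,8a-octahydro-1H-isochromen-1-one
Product: 11 (4aR,5R,6S,8aS)-5-methyl-3,4,4a,5,6,7,8,8a-octahydro-1H-isochromene-1,6-diol
Conditions: i-Bu2AlH (2.2 equiv), CH2Cl2, −78 °C; then aq. KNaC4H4O6
Reagents that add atoms: none
Why: partial hydride reduction of a δ-lactone stops at the lactol at low temperature, the first equivalent being consumed by the free hydroxyl.

Step 8
Reactants: 11 (4aR,5R,6S,8aS)-5-methyl-3,4,4a,5,6,7,8,8a-octahydro-1H-isochromene-1,6-diol; 12 ethyl(triphenyl)phosphonium iodide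
Product: 13 (1S,2R,3S,4S)-3-(2-hydroxyethyl)-4-[(1Z)-2-iodoprop-1-en-1-yl]-2-methylcyclohexan-1-ol
Conditions: 12 (4 equiv), n-BuLi, THF, 0 °C; I2, −78 °C; NaN(SiMe3)2, −20 °C; then 11, −78 to −20 °C
Reagents that add atoms: iodine, II
Why: Wittig olefination with the α-iodo ylide (Stork–Zhao type) on the open hydroxy-aldehyde form of the lactol should give the (Z)-2-iodopropenyl group with iodine cis to the ring and free the primary alcohol, the unstabilised ylide reacting at low temperature before C4a can epimerise.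

Step 9
Reactants: 13 (1S,2R,3S,4S)-3-(2-hydroxyethyl)-4-[(1Z)-2-iodoprop-1-en-1-yl]-2-methylcyclohexan-1-ol
Product: 14 2-{(1S,2R,3S,6S)-3-hydroxy-6-[(1Z)-2-iodoprop-1-en-1-yl]-2-methylcyclohexyl}acetaldehyde
Conditions: 2,2,6,6-tetramethylpiperidin-1-oxyl (10 mol %), PhI(OAc)2 (1.1 equiv), CH2Cl2, 20 °C
Reagents that add atoms: none
Why: oxoammonium-catalysed oxidation is selective for the primary over the hindered axial secondary alcohol, and the trans-1,3 relation of the C7 hydroxyl and the side chain prevents lactol formation.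

Step 10
Reactants: 14 2-{(1S,2R,3S,6S)-3-hydroxy-6-[(1Z)-2-iodoprop-1-en-1-yl]-2-methylcyclohexyl}acetaldehyde; 15 (2E)-2-methylbut-2-enal
Product: 18 (2E,4E)-2-{(1S,2R,3S,6S)-3-hydroxy-6-[(1Z)-2-iodoprop-1-en-1-yl]-2-methylcyclohexyl}-4-methylhexa-2,4-dienal, via N-cyclohexyl imine 16 (not isolated), via β-hydroxy imine 17 (not isolated)
Conditions: c-C6H11NH2, 4 Å molecular sieves, CH2Cl2, 20 °C, then evaporate; LiN(i-Pr)2 (2.1 equiv), THF, −78 °C; 15, −78 °C; then aq. oxalic acid, THF, 20 °C
Reagents that add atoms: none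
Why: directed aldol condensation through the aza-enolate of the aldimine (1,2-addition to 15, then acid hydrolysis and dehydration of the allylic β-hydroxy aldehyde) should give the thermodynamic (2E)-dienal with the butenyl unit of 15 unchanged and cis to the ring.

Step 11
Reactants: 18 (2E,4E)-2-{(1S,2R,3S,6S)-3-hydroxy-6-[(1Z)-2-iodoprop-1-en-1-yl]-2-methylcyclohexyl}-4-methylhexa-2,4-dienal
Product: 19 (2E,4E)-2-{(1S,2R,3S,6S)-3-hydroxy-2-methyl-6-[(1Z)-2-(trimethylstannyl)prop-1-en-1-yl]cyclohexyl}-4-methylhexa-2,4-dienal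
Conditions: Me3SnSnMe3 (1.5 equiv), Pd(PPh3)4 (5 mol %, zerovalent palladium), THF, 50 °C
Reagents that add atoms: hexamethyldistannane, C[Sn](C)(C)[Sn](C)(C)C
Why: palladium-catalysed stannylation of the alkenyl iodide (oxidative addition, transmetallation with the distannane, reductive elimination) proceeds with retention of the (Z)-geometry.

Step 12
Reactants: 19 (2E,4E)-2-{(1S,2R,3S,6S)-3-hydroxy-2-methyl-6-[(1Z)-2-(trimethylstannyl)prop-1-en-1-yl]cyclohexyl}-4-methylhexa-2,4-dienal
Product: 22 (1S,2R,4aS,7S,8R,8aS)-2-[(2E)-but-2-en-2-yl]-7-hydroxy-3,8-dimethyl-1,2,4a,5,6,7,8,8a-octahydronaphthalene-1-carbaldehyde, via alkenylcopper 20 (not isolated), via stannyl enol ether 21 (not isolated)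
Conditions: CuCl (3 equiv), DMF, 0 to 20 °C; then aq. NH4Cl/NH3 (pH 8); then 1,8-diazabicyclo[5.4.0]undec-7-ene (0.2 equiv), CH2Cl2, 20 °C
Reagents that add atoms: none
Why: Tin-to-copper exchange gives alkenylcopper 20, whose carbon C3 adds to the β-carbon (future C2) of the dienal through a copper–alkene π-complex, and the resulting enolate is held as stannyl enol ether 21 until work-up. The closest known reaction type is the CuCl-mediated intramolecular conjugate addition of alkenyltrimethylstannanes to α,β-unsaturated carbonyl compounds. Ring A closes in the 6-endo-trig mode, which the (Z)-geometry of the alkenylmetal (metal cis to C4a) allows. C2 is controlled by the (2E)-geometry of the dienal and by ring B: the butenyl group, cis to C8a on the alkene, must become pseudoaxial, and only the half-chair with C8 equatorial on the new ring avoids a 1,3-diaxial contact between butenyl and C8, which puts butenyl anti to C8 as in the target. C1 is set by protonation and base equilibration, the formyl group taking the equatorial position trans to C8 and cis to the pseudoaxial butenyl group. The step needs 1,4- over 1,2- and 1,6-addition: an uncharged organocopper does not attack the formyl group, and 1,6-attack would need an eight-membered ring holding an (E)-alkene.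

Step 13
Reactants: 22 (1S,2R,4aS,7S,8R,8aS)-2-[(2E)-but-2-en-2-yl]-7-hydroxy-3,8-dimethyl-1,2,4a,5,6,7,8,8a-octahydronaphthalene-1-carbaldehyde; 23 ethyl (2E)-4-(diethoxyphosphoryl)but-2-enoate
Product: 24 ethyl (2E,4E)-5-{(1S,2R,4aS,7S,8R,8aR)-2-[(2E)-but-2-en-2-yl]-7-hydroxy-3,8-dimethyl-1,2,4a,5,6,7,8,8a-octahydronaphthalen-1-yl}penta-2,4-dienoate
Conditions: 23 (2.5 equiv), LiN(SiMe3)2 (2.4 equiv), THF, −78 to 0 °C
Reagents that add atoms: none
Why: Horner–Wadsworth–Emmons olefination with the vinylogous phosphonate anion should give the (2E,4E)-dienoate, C1 already being in its more stable configuration and the excess anion covering the free hydroxyl.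

Step 14
Reactants: 24 ethyl (2E,4E)-5-{(1S,2R,4aS,7S,8R,8aR)-2-[(2E)-but-2-en-2-yl]-7-hydroxy-3,8-dimethyl-1,2,4a,5,6,7,8,8a-octahydronaphthalen-1-yl}penta-2,4-dienoate
Product: 26 (2E,4E)-5-{(1S,2R,4aS,7S,8R,8aR)-2-[(2E)-but-2-en-2-yl]-3,8-dimethyl-7-(sulfooxy)-1,2,4a,5,6,7,8,8a-octahydronaphthalen-1-yl}penta-2,4-dienoic acid, via sulfate ester 25 (not isolated)
Conditions: SO3·pyridine (5 equiv), pyridine, 40 °C; then LiOH, THF/MeOH/H2O, 20 °C; then 1 M HCl to pH 2, 0 °C, extraction into n-BuOH
Reagents that add atoms: sulfur trioxide pyridine complex, [O-]S(=O)(=O)[n+]1ccccc1; lithium hydroxide, [Li+].[OH-]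
Why: O-sulfation of the secondary alcohol followed by saponification of the ethyl ester should work in one flask because an alkyl sulfate monoanion is stable to aqueous hydroxide, and cold acidification gives the free acid form without touching any stereocentre.

**Compound list**

1 | 3-(benzyloxy)propanal | O=CCCOCc1ccccc1 | starting material
2 | 1-(triphenyl-λ5-phosphanylidene)propan-2-one | CC(=O)C=P(c1ccccc1)(c1ccccc1)c1ccccc1 | starting material
3 | (3E)-6-(benzyloxy)hex-3-en-2-one | CC(=O)/C=C/CCOCc1ccccc1 | intermediate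
4 | tri(propan-2-yl){[(3E)-6-(benzyloxy)hexa-1,3-dien-2-yl]oxy}silane | C=C(O[Si](C(C)C)(C(C)C)C(C)C)/C=C/CCOCc1ccccc1 | intermediate
5 | 2,2,2-trifluoroethyl prop-2-enoate | C=CC(=O)OCC(F)(F)F | starting material
6 | 2,2,2-trifluoroethyl (1S,2R)-2-[2-(benzyloxy)ethyl]-4-{[tri(propan-2-yl)silyl]oxy}cyclohex-3-ene-1-carboxylate (ester and side chain cis) | O=C(OCC(F)(F)F)[C@H]1CCC(O[Si](C(C)C)(C(C)C)C(C)C)=C[C@H]1CCOCc1ccccc1 | intermediate
7 | 2,2,2-trifluoroethyl (1S,2R,3R)-2-[2-(benzyloxy)ethyl]-3-methyl-4-oxocyclohexane-1-carboxylate (methyl trans to side chain) | O=C(OCC(F)(F)F)[C@H]1CCC(=O)[C@H](C)[C@H]1CCOCc1ccccc1 | intermediate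
8 | 2,2,2-trifluoroethyl (1S,2R,3R,4S)-2-[2-(benzyloxy)ethyl]-4-hydroxy-3-methylcyclohexane-1-carboxylate (hydroxyl cis to methyl) | O=C(OCC(F)(F)F)[C@H]1CC[C@H](O)[C@H](C)[C@H]1CCOCc1ccccc1 | intermediate
9 | diol ester: 2,2,2-trifluoroethyl (1S,2R,3R,4S)-4-hydroxy-2-(2-hydroxyethyl)-3-methylcyclohexane-1-carboxylate | O=C(OCC(F)(F)F)[C@H]1CC[C@H](O)[C@H](C)[C@H]1CCO | intermediate (not isolated)
10 | (4aR,5R,6S,8aS)-6-hydroxy-5-methyl-3,4,4a,5,6,7,8,8a-octahydro-1H-isochromen-1-one (cis-fused lactone) | O=C1[C@H]2CC[C@H](O)[C@H](C)[C@H]2CCO1 | intermediate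
11 | (4aR,5R,6S,8aS)-5-methyl-3,4,4a,5,6,7,8,8a-octahydro-1H-isochromene-1,6-diol (lactol, both C1 epimers) | OC1[C@H]2CC[C@H](O)[C@H](C)[C@H]2CCO1 | intermediate
12 | ethyl(triphenyl)phosphonium iodide | CC[P+](c1ccccc1)(c1ccccc1)c1ccccc1.[I-] | starting material
13 | (1S,2R,3S,4S)-3-(2-hydroxyethyl)-4-[(1Z)-2-iodoprop-1-en-1-yl]-2-methylcyclohexan-1-ol | C/C(I)=C/[C@H]1CC[C@H](O)[C@H](C)[C@H]1CCO | intermediate
14 | 2-{(1S,2R,3S,6S)-3-hydroxy-6-[(1Z)-2-iodoprop-1-en-1-yl]-2-methylcyclohexyl}acetaldehyde | C/C(I)=C/[C@H]1CC[C@H](O)[C@H](C)[C@H]1CC=O | intermediate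
15 | (2E)-2-methylbut-2-enal (tiglic aldehyde) | C/C=C(\C)C=O | starting material
16 | N-cyclohexyl imine of 14 | C/C(I)=C/[C@H]1CC[C@H](O)[C@H](C)[C@H]1CC=NC1CCCCC1 | intermediate (not isolated)
17 | β-hydroxy imine, aldol adduct of 16 and 15 (two new centres unassigned) | C/C(I)=C/[C@H]1CC[C@H](O)[C@H](C)[C@H]1C(C=NC1CCCCC1)C(O)/C(C)=C/C | intermediate (not isolated)
18 | (2E,4E)-2-{(1S,2R,3S,6S)-3-hydroxy-6-[(1Z)-2-iodoprop-1-en-1-yl]-2-methylcyclohexyl}-4-methylhexa-2,4-dienal | C/C(I)=C/[C@H]1CC[C@H](O)[C@H](C)[C@H]1/C(C=O)=C\C(C)=C\C | intermediate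
19 | (2E,4E)-2-{(1S,2R,3S,6S)-3-hydroxy-2-methyl-6-[(1Z)-2-(trimethylstannyl)prop-1-en-1-yl]cyclohexyl}-4-methylhexa-2,4-dienal | C/C([Sn](C)(C)C)=C/[C@H]1CC[C@H](O)[C@H](C)[C@H]1/C(C=O)=C\C(C)=C\C | intermediate
20 | alkenylcopper: 19 with copper in place of the trimethylstannyl group | C/C([Cu])=C/[C@H]1CC[C@H](O)[C@H](C)[C@H]1/C(C=O)=C\C(C)=C\C | intermediate (not isolated)
21 | O-trimethylstannyl enol ether of 22 (C1=CH–OSnMe3, other centres as in 22) | C/C=C(\C)[C@@H]1C(C)=C[C@H]2CC[C@H](O)[C@H](C)[C@H]2C1=CO[Sn](C)(C)C | intermediate (not isolated)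
22 | (1S,2R,4aS,7S,8R,8aS)-2-[(2E)-but-2-en-2-yl]-7-hydroxy-3,8-dimethyl-1,2,4a,5,6,7,8,8a-octahydronaphthalene-1-carbaldehyde | C/C=C(\C)[C@@H]1C(C)=C[C@H]2CC[C@H](O)[C@H](C)[C@H]2[C@@H]1C=O | intermediate
23 | ethyl (2E)-4-(diethoxyphosphoryl)but-2-enoate | CCOC(=O)/C=C/CP(=O)(OCC)OCC | starting material
24 | ethyl (2E,4E)-5-{(1S,2R,4aS,7S,8R,8aR)-2-[(2E)-but-2-en-2-yl]-7-hydroxy-3,8-dimethyl-1,2,4a,5,6,7,8,8a-octahydronaphthalen-1-yl}penta-2,4-dienoate | C/C=C(\C)[C@@H]1C(C)=C[C@H]2CC[C@H](O)[C@H](C)[C@H]2[C@@H]1/C=C/C=C/C(=O)OCC | intermediate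
25 | sulfate ester: 7-O-sulfate of 24 (ethyl ester of 26) | C/C=C(\C)[C@@H]1C(C)=C[C@H]2CC[C@H](OS(=O)(=O)O)[C@H](C)[C@H]2[C@@H]1/C=C/C=C/C(=O)OCC | intermediate (not isolated)
26 | (2E,4E)-5-{(1S,2R,4aS,7S,8R,8aR)-2-[(2E)-but-2-en-2-yl]-3,8-dimethyl-7-(sulfooxy)-1,2,4a,5,6,7,8,8a-octahydronaphthalen-1-yl}penta-2,4-dienoic acid (CNP0450810.2) | C/C=C(\C)[C@@H]1C(C)=C[C@H]2CC[C@H](OS(=O)(=O)O)[C@H](C)[C@H]2[C@@H]1/C=C/C=C/C(=O)O | target

**Count and risks**

Total step count: 14. Longest linear sequence: 14 steps (1 to 26).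

The three steps most likely to fail:

Step 12 (ring closure). The tin-to-copper exchange may be slower than protonolysis of the alkenylcopper by the free hydroxyl, and the facial selectivity at C2 rests on a conformational argument, so a poor diastereomer ratio is possible. The fallback sets out from iodide 18, with step 11 left out. Slow addition of Bu3SnH with azobis(isobutyronitrile) in benzene at 80 °C generates the alkenyl radical, which should close the same C2–C3 bond by a 6-endo radical cyclisation onto the β-carbon of the dienal. Reduction of the α-formyl radical by the tin hydride and base equilibration bring the route back at aldehyde 22. This fallback makes no new compound (F0).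

Step 11 (stannylation). The alkenylpalladium intermediate may add to the tethered dienal (Heck-type carbopalladation), or the distannane may add across the diene before tin is transferred. The fallback again sets out from 18 and closes the ring without tin by a nickel-mediated reductive conjugate addition: Ni(cod)2 (zerovalent nickel, 1.5 equiv), Et3SiCl (3 equiv), pyridine, DMF, 20 °C. The dienal is engaged as a 1-silyloxyallylnickel species that couples with the alkenyl iodide at the allyl terminus remote from oxygen, giving the bis(triethylsilyl) enol ether F1. Treatment with 1 M HCl in THF and then base equilibration bring the route back at 22; compounds 19 to 21 are bypassed.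

Step 4 (methylation). The fluoride-generated enolate may exchange protons with the product (over-methylation, loss of regiocontrol), be O-methylated, or epimerise the ester-bearing centre. The fallback sets out from 6. Simmons–Smith cyclopropanation of the silyl enol ether (Et2Zn, CH2I2, CH2Cl2, 0 °C) from the face anti to both substituents gives the siloxycyclopropane F2. Acid-induced ring opening (TsOH·H2O, wet CH2Cl2, 20 °C) cleaves the bond between the oxygen-bearing carbon and the methylene group and brings the route back at ketone 7 with the same methyl configuration, without an enolate being formed.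

**Further compounds**

F0 | step 12 | none | none
F1 | step 11 | bis(triethylsilyl) enol ether of 22 (C1=CH–OSiEt3 and C7–OSiEt3) | C/C=C(\C)[C@@H]1C(C)=C[C@H]2CC[C@H](O[Si](CC)(CC)CC)[C@H](C)[C@H]2C1=CO[Si](CC)(CC)CC
F2 | step 4 | siloxycyclopropane: 2,2,2-trifluoroethyl 5-[2-(benzyloxy)ethyl]-1-{[tri(propan-2-yl)silyl]oxy}bicyclo[4.1.0]heptane-4-carboxylate (methylene bridge trans to ester and side chain) | O=C(OCC(F)(F)F)[C@H]1CC[C@]2(O[Si](C(C)C)(C(C)C)C(C)C)C[C@@H]2[C@H]1CCOCc1ccccc1
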